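**Strategy.** Ring numbering: C1 (free OH), C2, C3 (methyl carbinol), C4, C5 (CH2), C6 (side-chain carbon). The ring is cut at C1–C6 and C4–C5 into a (Z)-iodo-enal (C1–C4) and a 2-substituted butadiene whose vinyl group supplies C5 and C6 and which carries the whole side chain. Platinum-catalysed 1,4-diboration turns the diene into a vicinal dinucleophile; in one pot, allylboration of the aldehyde forms C1–C6 with the C1 and C6 stereocentres and the exocyclic methylene, and an intramolecular B-alkyl Suzuki coupling forms C4–C5. The step exploits the homoallylic alcohol HO–C1–C6–C(=CH2) and the ring methylene C5. The new C3=C4 alkene then gives the trans C3–OH/C4–angelate by directed epoxidation and carboxylate opening.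

Key step: step 9

Remark: pinacol buta-2,3-dien-1-ylboronate (10) is taken as a purchasable reagent; side-chain locants are C1' (exocyclic =CH2), C2' (alkene carbon on C6), C3' (carbinol), C4' (CH2), then the prenyl or oxirane end.

Step 1
Reactants: 1 pent-1-en-4-yn-3-ol (racemic)
Product: 3 rac-(1Z)-1-iodo-2-methylpenta-1,4-dien-3-ol, via alkenylmagnesium alkoxide chelate 2 (not isolated)
Conditions: MeMgBr (3 equiv), CuI (10 mol%), THF, −10 to 23 °C; then I2, THF, −78 to 0 °C
Reagents that add atoms: methylmagnesium bromide C[Mg]Br; iodine II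
Why: Copper-catalysed, alkoxide-directed anti-carbomagnesiation of the propargylic alcohol puts methyl on the proximal alkyne carbon and magnesium on the terminus inside a five-membered chelate, so iodinolysis should give the alkenyl iodide with iodine cis to the carbinol carbon (Z), the vinyl group being inert.

Step 2
Reactants: 3 rac-(1Z)-1-iodo-2-methylpenta-1,4-dien-3-ol
Product: 4 (1Z,3S)-1-iodo-2-methylpenta-1,4-dien-3-ol
Conditions: Novozym 435 (immobilised Candida antarctica lipase B), vinyl acetate, hexane, 30 °C, run past half conversion; chromatography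
Reagents that add atoms: none
Why: Lipase kinetic resolution: by the Kazlauskas rule (large group = iodoalkenyl, medium group = vinyl) the enzyme should acetylate the (R)-alcohol and leave the (S)-alcohol, which is separated from the acetate.

Step 3
Reactants: 4 (1Z,3S)-1-iodo-2-methylpenta-1,4-dien-3-ol
Product: 5 1-({[(1Z,3S)-1-iodo-2-methylpenta-1,4-dien-3-yl]oxy}methyl)-4-methoxybenzene (PMB ether)
Conditions: NaH, PMBCl, Bu4NI (cat.), DMF, 0 to 23 °C
Reagents that add atoms: 4-methoxybenzyl chloride COc1ccc(CCl)cc1
Why: Williamson etherification of the sodium alkoxide; the alkenyl iodide has no β-hydrogen to eliminate and the stereocentre is not touched.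

Step 4
Reactants: 5 PMB ether of the (3S)-iodo-dienol
Product: 7 (2R,3Z)-4-iodo-2-[(4-methoxyphenyl)methoxy]-3-methylbut-3-enal, via vicinal diol 6 (not isolated)
Conditions: OsO4 (2 mol%), NaIO4 (4 equiv), 2,6-lutidine, 1,4-dioxane/H2O (3:1), 23 °C; used crude
Reagents that add atoms: osmium tetroxide O=[Os](=O)(=O)=O; sodium periodate [Na+].[O-]I(=O)(=O)=O
Why: Lemieux–Johnson cleavage, in which OsO4 should choose the monosubstituted vinyl group over the halogen-deactivated trisubstituted iodoalkene; the α-alkoxy aldehyde is used at once to avoid epimerisation at C2.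

Step 5
Reactants: 8 4-methylpent-3-en-1-ol
Product: 9 4-methylpent-3-enal
Conditions: Dess–Martin periodinane, NaHCO3, CH2Cl2, 0 °C; used directly
Reagents that add atoms: none
Why: Buffered Dess–Martin oxidation should stop at the β,γ-unsaturated aldehyde without moving the alkene into conjugation.

Step 6
Reactants: 9 4-methylpent-3-enal; 10 2-(buta-2,3-dien-1-yl)-4,4,5,5-tetramethyl-1,3,2-dioxaborolane
Product: 11 (4S)-7-methyl-3-methylideneocta-1,6-dien-4-ol
Conditions: (R)-TRIP (3,3'-bis(2,4,6-triisopropylphenyl)-1,1'-binaphthyl-2,2'-diyl hydrogen phosphate, 5 mol%), 4 Å MS, toluene, −30 °C; aqueous work-up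
Reagents that add atoms: none
Why: Chiral-phosphoric-acid-catalysed homoallenylboration: γ-attack through a chair six-membered transition state turns the allene into the buta-1,3-dien-2-yl group, and the catalyst antipode is the one expected, by the allylboration model, to add to the Re face and set (S)-C4.

Step 7
Reactants: 11 (4S)-7-methyl-3-methylideneocta-1,6-dien-4-ol
Product: 12 triethyl{[(4S)-7-methyl-3-methylideneocta-1,6-dien-4-yl]oxy}silane
Conditions: TESCl, imidazole, CH2Cl2, 0 °C
Reagents that add atoms: chlorotriethylsilane CC[Si](Cl)(CC)CC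
Why: Silyl ether formation masks the allylic oxygen with a group that survives base and zerovalent platinum and palladium but leaves under mild acid.

Step 8
Reactants: 12 triethylsilyl ether of the dienol
Product: 13 2,2'-{(2E)-2-[(1S)-4-methyl-1-(triethylsilyloxy)pent-3-en-1-yl]but-2-ene-1,4-diyl}bis(4,4,5,5-tetramethyl-1,3,2-dioxaborolane) (the two CH2Bpin groups cis)
Conditions: B2pin2 (1.05 equiv), Pt(PPh3)4 (3 mol%), toluene, 80 °C
Reagents that add atoms: bis(pinacolato)diboron CC1(C)OB(OC1(C)C)B1OC(C)(C)C(C)(C)O1
Why: Platinum-catalysed 1,4-diboration of the s-cis diene should give the bis(allylic) boronate with both CH2Bpin groups on one side of the new alkene, while the isolated trisubstituted alkene does not react with the phosphine-bound zerovalent platinum catalyst.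

Step 9
Reactants: 13 bis(allylic) boronate; 7 (2R,3Z)-4-iodo-2-[(4-methoxyphenyl)methoxy]-3-methylbut-3-enal
Product: 15 (1S,2R,6R)-2-[(4-methoxyphenyl)methoxy]-3-methyl-6-[(3S)-6-methyl-3-(triethylsilyloxy)hepta-1,5-dien-2-yl]cyclohex-3-en-1-ol, via open-chain allylboration adduct 14 (not isolated)
Conditions: toluene, 4 Å MS, 23 °C; then Pd(OAc)2 (5 mol%), RuPhos (10 mol%), KOH (3 equiv), THF/H2O (10:1), 70 °C
Reagents that add atoms: none
Why: Stage one is an uncatalysed allylboration in which the aldehyde of 7 binds the boron on C1' of 13 and the γ-carbon (future C6) adds through a chair six-membered transition state, forming C1–C6, moving the alkene to C2'=C1' and leaving the other boron as a non-allylic primary CH2Bpin (14); in stage two zerovalent palladium (from Pd(OAc)2) inserts into the alkenyl C–I bond, the primary boronate transmetalates with help of hydroxide and the neighbouring C1 alkoxide (five-membered borate), and reductive elimination forms C4–C5 (intramolecular B-alkyl Suzuki–Miyaura coupling). The closest known reaction types are additions of γ-substituted allyl pinacol boronates to α-alkoxy aldehydes and the allylation/cross-coupling use of diene-derived bis(boronates). Only stage two closes a ring: the cyclohexene forms by C(sp3)–C(sp2) reductive elimination from a seven-membered palladacycle, which the (Z) alkenyl iodide allows by holding both termini on one side. C1 is set by the C2 stereocentre of 7, because a (Z)-type γ-substituted boronate should attack an α-alkoxy aldehyde through the Cornforth arrangement to give the 1,2-anti pattern (C1–OH cis to C2–OPMB in the ring), and C6 is set by the alkene geometry of 13 (CH2Bpin on the γ-carbon cis to the boron-bearing CH2, axial in the chair), which gives the syn adduct, that is the side chain cis to C1–OH. The step needs the aldehyde to react with the right one of the two allylboronate units, which is secured because the other would have to build a quaternary carbon next to the branched silyloxy carbon, and it needs transmetalation to outrun β-hydride elimination, for which the bulky electron-rich biarylphosphine and the intramolecular borate are chosen.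

Step 10
Reactants: 15 cyclohexenol
Product: 16 tert-butyldimethylsilyl ether of 15 at O1
Conditions: TBSOTf, 2,6-lutidine, CH2Cl2, −78 to 0 °C
Reagents that add atoms: tert-butyldimethylsilyl trifluoromethanesulfonate CC(C)(C)[Si](C)(C)OS(=O)(=O)C(F)(F)F
Why: Silyl triflate silylation of the only free hydroxyl (hindered, axial C1–OH) reserves this position as the one that stays unacylated.

Step 11
Reactants: 16 O1-TBS ether
Product: 17 (1R,5R,6S)-6-[(tert-butyldimethylsilyl)oxy]-2-methyl-5-[(3S)-6-methyl-3-(triethylsilyloxy)hepta-1,5-dien-2-yl]cyclohex-2-en-1-ol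
Conditions: DDQ, CH2Cl2/pH 7 buffer (10:1), 0 °C
Reagents that add atoms: none
Why: Oxidative PMB cleavage (electron transfer from the electron-rich benzyl ether, then hydrolysis of the oxocarbenium ion) should free only the allylic hydroxyl (target C2), both silyl ethers being stable.

Step 12
Reactants: 17 allylic alcohol
Product: 18 cis-epoxy alcohol (7-oxabicyclo[4.1.0]heptan-2-ol core; oxirane over target C3–C4 on the face of the C2 hydroxyl; O1-TBS and O3'-TES retained)
Conditions: VO(acac)2 (5 mol%), t-BuOOH (1.3 equiv, decane), CH2Cl2, 0 to 23 °C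
Reagents that add atoms: tert-butyl hydroperoxide CC(C)(C)OO
Why: Vanadium-catalysed hydroxyl-directed epoxidation delivers the peroxide oxygen within the vanadate ester of the allylic alcohol, so the oxirane should form syn to C2–OH (sets C3) and the two side-chain alkenes, which have no free allylic hydroxyl, are left.

Step 13
Reactants: 18 cis-epoxy alcohol
Product: 19 C4 angelate 2,3-diol (ring configured as in 23; O1-TBS, O3'-TES)
Conditions: angelic acid (2 equiv), Ti(OiPr)4 (1.5 equiv), CH2Cl2, 23 °C
Reagents that add atoms: angelic acid C/C=C(/C)C(=O)O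
Why: Titanium-mediated regioselective opening of a 2,3-epoxy alcohol by a carboxylic acid: the acid should attack C4 with inversion (the secondary carbon remote from the carbinol, and the one that opens trans-diaxially with the C6 substituent equatorial, Fürst–Plattner rule), which sets the C4 angelate trans to the C3 tertiary hydroxyl.

Step 14
Reactants: 19 C4 angelate 2,3-diol
Product: 20 C4 angelate with free C2, C3 and C3' hydroxyls (O1-TBS retained)
Conditions: PPTS (0.2 equiv), MeOH/CH2Cl2, 0 °C
Reagents that add atoms: none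
Why: Acid-catalysed methanolysis should remove the less hindered triethylsilyl ether and keep the tert-butyldimethylsilyl ether; no stereocentre is involved.

Step 15
Reactants: 20 triol
Product: 21 tris-angelate (C2, C4, C3') with free C3–OH and O1-TBS
Conditions: angelic acid, 2,4,6-trichlorobenzoyl chloride, Et3N, toluene, 23 °C; then 20, DMAP, toluene, 70 °C
Reagents that add atoms: angelic acid C/C=C(/C)C(=O)O
Why: Yamaguchi esterification through the mixed anhydride acylates the two secondary hydroxyls while the tertiary C3–OH stays free, and this activation is chosen because it is known to preserve the (Z) geometry of angelic acid.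

Step 16
Reactants: 21 tris-angelate
Product: 22 O1-TBS ether of the target (side-chain (S)-epoxide in place)
Conditions: L-fructose-derived enantiomer of the Shi ketone (0.3 equiv), Oxone, K2CO3, Bu4NHSO4 (cat.), MeCN/CH2(OMe)2/aq. Na2B4O7 buffer, 0 °C
Reagents that add atoms: potassium peroxymonosulfate [K+].[O-]S(=O)(=O)OO
Why: Shi asymmetric epoxidation: the chiral dioxirane should react with the electron-rich trisubstituted alkene much faster than with the 1,1-disubstituted alkene or the three electron-poor enoates, and the catalyst antipode is chosen so that the spiro transition state gives the (S)-oxirane carbon.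

Step 17
Reactants: 22 O1-TBS ether of the target
Product: 23 CNP0421750.2, (1S,2S,3R,4S,6R)-6-{(3S)-3-(angeloyloxy)-4-[(2S)-3,3-dimethyloxiran-2-yl]but-1-en-2-yl}-1,3-dihydroxy-3-methylcyclohexane-2,4-diyl bis[(2Z)-2-methylbut-2-enoate]
Conditions: TBAF, AcOH (1:1), THF, 23 °C
Reagents that add atoms: none
Why: Fluoride-induced desilylation, buffered with acetic acid so that the freed C1 hydroxyl stays protonated and neither acyl migration from the cis C2 angelate nor epoxide opening should take place.

**Compound list**

1 | pent-1-en-4-yn-3-ol (racemic) | C=CC(O)C#C | starting material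
2 | cyclic (Z)-alkenylmagnesium alkoxide chelate | C=CC1O[Mg]C=C1C | intermediate
3 | rac-(1Z)-1-iodo-2-methylpenta-1,4-dien-3-ol | C=CC(O)/C(C)=C\I | intermediate
4 | (1Z,3S)-1-iodo-2-methylpenta-1,4-dien-3-ol | I/C=C(C)\[C@@H](O)C=C | intermediate
5 | 1-({[(1Z,3S)-1-iodo-2-methylpenta-1,4-dien-3-yl]oxy}methyl)-4-methoxybenzene | I/C=C(C)\[C@@H](OCc1ccc(OC)cc1)C=C | intermediate
6 | (3R,4Z)-5-iodo-3-[(4-methoxyphenyl)methoxy]-4-methylpent-4-ene-1,2-diol (both C2 epimers) | I/C=C(C)\[C@@H](OCc1ccc(OC)cc1)C(O)CO | intermediate
7 | (2R,3Z)-4-iodo-2-[(4-methoxyphenyl)methoxy]-3-methylbut-3-enal | I/C=C(C)\[C@@H](OCc1ccc(OC)cc1)C=O | intermediate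
8 | 4-methylpent-3-en-1-ol | CC(C)=CCCO | starting material
9 | 4-methylpent-3-enal | CC(C)=CCC=O | intermediate
10 | 2-(buta-2,3-dien-1-yl)-4,4,5,5-tetramethyl-1,3,2-dioxaborolane | C=C=CCB1OC(C)(C)C(C)(C)O1 | starting material
11 | (4S)-7-methyl-3-methylideneocta-1,6-dien-4-ol | C=C([C@H](CC=C(C)C)O)C=C | intermediate
12 | triethyl{[(4S)-7-methyl-3-methylideneocta-1,6-dien-4-yl]oxy}silane | C=C([C@H](CC=C(C)C)O[Si](CC)(CC)CC)C=C | intermediate
13 | 2,2'-{(2E)-2-[(1S)-4-methyl-1-(triethylsilyloxy)pent-3-en-1-yl]but-2-ene-1,4-diyl}bis(4,4,5,5-tetramethyl-1,3,2-dioxaborolane) | CC1(C)OB(C/C=C(\CB2OC(C)(C)C(C)(C)O2)[C@H](CC=C(C)C)O[Si](CC)(CC)CC)OC1(C)C | intermediate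
14 | open-chain allylboration adduct: O-boryl carbinol at C1, CH2Bpin on C6, (Z)-alkenyl iodide, PMB ether at C2, TES ether at C3' | C=C([C@H](CC=C(C)C)O[Si](CC)(CC)CC)[C@@H](CB1OC(C)(C)C(C)(C)O1)[C@H](OB2OC(C)(C)C(C)(C)O2)[C@H](OCc3ccc(OC)cc3)/C(C)=C\I | intermediate
15 | (1S,2R,6R)-2-[(4-methoxyphenyl)methoxy]-3-methyl-6-[(3S)-6-methyl-3-(triethylsilyloxy)hepta-1,5-dien-2-yl]cyclohex-3-en-1-ol | C=C([C@H](CC=C(C)C)O[Si](CC)(CC)CC)[C@H]1CC=C(C)[C@@H](OCc2ccc(OC)cc2)[C@H]1O | intermediate
16 | O1-tert-butyldimethylsilyl ether of 15 | C=C([C@H](CC=C(C)C)O[Si](CC)(CC)CC)[C@H]1CC=C(C)[C@@H](OCc2ccc(OC)cc2)[C@H]1O[Si](C)(C)C(C)(C)C | intermediate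
17 | (1R,5R,6S)-6-[(tert-butyldimethylsilyl)oxy]-2-methyl-5-[(3S)-6-methyl-3-(triethylsilyloxy)hepta-1,5-dien-2-yl]cyclohex-2-en-1-ol | C=C([C@H](CC=C(C)C)O[Si](CC)(CC)CC)[C@H]1CC=C(C)[C@@H](O)[C@H]1O[Si](C)(C)C(C)(C)C | intermediate
18 | cis-epoxy alcohol: oxirane over C3–C4 on the face of C2–OH, O1-TBS, O3'-TES | C=C([C@H](CC=C(C)C)O[Si](CC)(CC)CC)[C@H]1C[C@H]2O[C@@]2(C)[C@@H](O)[C@H]1O[Si](C)(C)C(C)(C)C | intermediate
19 | C4 angelate, C2 and C3 hydroxyls free, O1-TBS, O3'-TES (ring configured as in 23) | C=C([C@H](CC=C(C)C)O[Si](CC)(CC)CC)[C@H]1C[C@H](OC(=O)/C(C)=C\C)[C@@](C)(O)[C@@H](O)[C@H]1O[Si](C)(C)C(C)(C)C | intermediate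
20 | C4 angelate, C2, C3 and C3' hydroxyls free, O1-TBS | C=C([C@H](CC=C(C)C)O)[C@H]1C[C@H](OC(=O)/C(C)=C\C)[C@@](C)(O)[C@@H](O)[C@H]1O[Si](C)(C)C(C)(C)C | intermediate
21 | C2, C4, C3' tris-angelate, C3–OH free, O1-TBS, side-chain trisubstituted alkene | C=C([C@H](CC=C(C)C)OC(=O)/C(C)=C\C)[C@H]1C[C@H](OC(=O)/C(C)=C\C)[C@@](C)(O)[C@@H](OC(=O)/C(C)=C\C)[C@H]1O[Si](C)(C)C(C)(C)C | intermediate
22 | O1-tert-butyldimethylsilyl ether of the target | C=C([C@H](C[C@@H]1OC1(C)C)OC(=O)/C(C)=C\C)[C@H]1C[C@H](OC(=O)/C(C)=C\C)[C@@](C)(O)[C@@H](OC(=O)/C(C)=C\C)[C@H]1O[Si](C)(C)C(C)(C)C | intermediate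
23 | CNP0421750.2, (1S,2S,3R,4S,6R)-6-{(3S)-3-(angeloyloxy)-4-[(2S)-3,3-dimethyloxiran-2-yl]but-1-en-2-yl}-1,3-dihydroxy-3-methylcyclohexane-2,4-diyl bis[(2Z)-2-methylbut-2-enoate] | C=C([C@H](C[C@@H]1OC1(C)C)OC(=O)/C(C)=C\C)[C@H]1C[C@H](OC(=O)/C(C)=C\C)[C@@](C)(O)[C@@H](OC(=O)/C(C)=C\C)[C@H]1O | target

**Step count.** Total: 17 steps. Longest linear sequence: 13 steps (steps 1–4, then 9–17; the branch through steps 5–8 is equally long).

**Steps most likely to fail**

Step 9. In stage two, slow transmetalation of the β-branched primary pinacol boronate may let β-hydride elimination, protodeboronation or insertion of the alkenylpalladium into the nearby 1,1-disubstituted alkene overtake ring closure. In stage one, the C3' stereocentre on the boronate may oppose the facial preference of the aldehyde and erode the diastereoselectivity. The fallback separates the two bond formations and closes the ring by a cross-electrophile coupling. It sets out from 14: the allylboration is run alone and the adduct is oxidised in the same flask (NaBO3·4H2O, THF/H2O) to the open-chain diol with a primary CH2OH on C6 and the free C1 carbinol F1. Appel-type iodination of the primary hydroxyl (I2, PPh3, imidazole, CH2Cl2, 0 °C) should give the alkyl iodide F2. Nickel-catalysed reductive cyclisation of the alkyl iodide onto the alkenyl iodide (NiBr2·glyme, 4,4'-di-tert-butyl-2,2'-bipyridine, Mn powder, DMA, 23 °C) should then form C4–C5 and return to the route at 15.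

Step 13. The Lewis acid may ionise the epoxide toward the tertiary C3, giving attack at the wrong carbon or rearrangement to a ketone by hydride shift, or the hindered C4 may not react with the weakly nucleophilic acid. The fallback uses hydroxide as nucleophile and esterifies afterwards. It sets out from 18: NaOH in DMSO/H2O at 80 °C should open the oxirane at the secondary C4 in the trans-diaxial sense to the C2, C3, C4 triol F3. PPTS in MeOH removes the triethylsilyl group to give the tetraol F4. Threefold Yamaguchi angeloylation of the three secondary hydroxyls (C2, C4, C3') then returns to the route at 21.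

Step 15. Acylation of the hindered C2 hydroxyl may stall, and under forcing conditions the activated acyl donor may isomerise from Z to E, giving tiglate esters. The fallback builds the Z alkenes on the esters. It sets out from 20: carbodiimide esterification (EDC·HCl, DMAP, CH2Cl2) with 2-[bis(2,2,2-trifluoroethoxy)phosphoryl]propanoic acid should give the C2, C3' bis(phosphonopropanoate) F5. Still–Gennari olefination with acetaldehyde (KHMDS, 18-crown-6, THF, −78 °C) should give both (Z)-2-methylbut-2-enoates and return to the route at 21.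

**Further compounds**

F1 | step 9 | open-chain diol from 14 (CH2OH on C6, free C1–OH, (Z)-alkenyl iodide, C2 PMB ether, C3' TES ether) | C=C([C@H](CC=C(C)C)O[Si](CC)(CC)CC)[C@@H](CO)[C@H](O)[C@H](OCc1ccc(OC)cc1)/C(C)=C\I
F2 | step 9 | primary alkyl iodide from F1 (CH2I on C6, free C1–OH) | C=C([C@H](CC=C(C)C)O[Si](CC)(CC)CC)[C@@H](CI)[C@H](O)[C@H](OCc1ccc(OC)cc1)/C(C)=C\I
F3 | step 13 | C2, C3, C4 triol with O1-TBS and O3'-TES (C4–OH trans to C3–OH) | C=C([C@H](CC=C(C)C)O[Si](CC)(CC)CC)[C@H]1C[C@H](O)[C@@](C)(O)[C@@H](O)[C@H]1O[Si](C)(C)C(C)(C)C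
F4 | step 13 | C2, C3, C4, C3' tetraol with O1-TBS | C=C([C@H](CC=C(C)C)O)[C@H]1C[C@H](O)[C@@](C)(O)[C@@H](O)[C@H]1O[Si](C)(C)C(C)(C)C
F5 | step 15 | C4 angelate C2, C3' bis{2-[bis(2,2,2-trifluoroethoxy)phosphoryl]propanoate} with O1-TBS | C=C([C@H](CC=C(C)C)OC(=O)C(C)P(=O)(OCC(F)(F)F)OCC(F)(F)F)[C@H]1C[C@H](OC(=O)/C(C)=C\C)[C@@](C)(O)[C@@H](OC(=O)C(C)P(=O)(OCC(F)(F)F)OCC(F)(F)F)[C@H]1O[Si](C)(C)C(C)(C)C
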